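**Retrosynthetic overview**
1. The two ent-labdane halves are disconnected at C15–C12′, a vinylogous SN2′ union of a 2-silyloxyfuran with a 14-acetoxy alkylidene lactone. Both partners come from one intermediate, andrographolide 3,19-acetonide, whose lactone is built from a C12 aldehyde and (S)-3-hydroxybutyrolactone.
2. Enabling feature: in ring A the two oxygenated carbons C3 and C19 flank C4, so C3–C4(CH3)–C19 is a masked 2-methylmalonyl unit. C3 is an acyl carbon that can be joined to C2, and C4, then lying between two carbonyls, becomes the radical that attacks C5.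
3. Key step, one flask: acyl transfer makes C2–C3, then Mn(OAc)3/Cu(OAc)2 closes ring A (C4–C5) and ring B (C9–C10) of an acyclic E,E-diene and leaves the C8=C17 exocyclic olefin. C4, C5, C9 and C10 are set, the absolute sense by an 8-phenylmenthyl ester.
4. Ring order: ring A, ring B (same operation), the hydroxy-lactone of the common intermediate, then both butenolides of the dimer in the union. The acyclic precursor comes from geranyl chloride in five steps.

Key step: step 8

Remark on the chemistry (assumption): the 8-phenylmenthyl ester is taken to induce the same facial sense as in related oxidative cyclizations of 3-oxo esters, so that the (1S,2R,5S) auxiliary leads to the ent-labdane series drawn; if the opposite sense is found, the (1R,2S,5R) antipode is used and nothing else changes.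

**Step 1**
Reactants: 1 geranyl chloride
Product: 2 methyl (3E)-4,8-dimethylnona-3,7-dienoate
Conditions: CO (20 atm), MeOH, PdCl2(PPh3)2 (2 mol %), i-Pr2NEt, THF, 50 °C
Reagents that add atoms: carbon monoxide, [C-]#[O+]; methanol, CO
Why: Palladium-catalysed alkoxycarbonylation of the allylic chloride through a π-allyl complex should place CO at the unhindered primary terminus and keep the E olefin, giving the β,γ-unsaturated ester that supplies C11 and C12.

**Step 2**
Reactants: 2 methyl (3E)-4,8-dimethylnona-3,7-dienoate
Product: 3 methyl (3E,7E)-4,8-dimethyl-9-oxonona-3,7-dienoate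
Conditions: SeO2 (1.1 equiv), 1,4-dioxane/H2O, 80 °C
Reagents that add atoms: selenium dioxide, O=[Se]=O
Why: Riley allylic oxidation (ene reaction, then [2,3]-shift) should attack the E methyl group of the more electron-rich terminal trisubstituted olefin and give the E enal.

**Step 3**
Reactants: 3 methyl (3E,7E)-4,8-dimethyl-9-oxonona-3,7-dienoate
Product: 4 methyl (3E,7E)-4,8-dimethyldeca-3,7,9-trienoate
Conditions: Ph3PCH3Br, KN(SiMe3)2, THF, −78 °C; then 3, −78 → 0 °C
Reagents that add atoms: methyltriphenylphosphonium bromide, C[P+](c1ccccc1)(c1ccccc1)c1ccccc1.[Br-]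
Why: Wittig methylenation of the aldehyde is faster than any reaction of the ylide with the ester and leaves both E olefins untouched; the new vinyl carbon is C2.

**Step 4**
Reactants: 4 methyl (3E,7E)-4,8-dimethyldeca-3,7,9-trienoate
Product: 6 methyl (3E,7E)-10-hydroxy-4,8-dimethyldeca-3,7-dienoate, via B-alkyl-9-borabicyclononane 5 (not isolated)
Conditions: 9-BBN, THF, 0 → 25 °C; then H2O2, pH 7 phosphate buffer, 0 °C
Reagents that add atoms: hydrogen peroxide, OO
Why: Hydroboration with the bulky borane should occur only at the monosubstituted terminus of the diene (boron on C2) and spare the trisubstituted olefins; buffered oxidation keeps the methyl ester.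

**Step 5**
Reactants: 6 methyl (3E,7E)-10-hydroxy-4,8-dimethyldeca-3,7-dienoate
Product: 7 methyl (3E,7E)-10-iodo-4,8-dimethyldeca-3,7-dienoate
Conditions: I2, PPh3, imidazole, CH2Cl2, 0 °C
Reagents that add atoms: iodine, II
Why: Appel-type iodination converts the unhindered primary alcohol by SN2 displacement of the alkoxyphosphonium group.

**Step 6**
Reactants: 8 (1S,2R,5S)-8-phenylmenthol; 9 methyl Meldrum's acid (2,2,5-trimethyl-1,3-dioxane-4,6-dione)
Product: 10 (1S,2R,5S)-8-phenylmenthyl hydrogen 2-methylmalonate
Conditions: toluene, 110 °C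
Reagents that add atoms: none
Why: Alcoholysis of the cyclic acylal with loss of acetone gives the malonic half ester; the malonate carbon (future C4) needs no control because it later becomes a planar radical.

**Step 7**
Reactants: 10 (1S,2R,5S)-8-phenylmenthyl hydrogen 2-methylmalonate
Product: 11 (1S,2R,5S)-8-phenylmenthyl 3-fluoro-2-methyl-3-oxopropanoate
Conditions: cyanuric fluoride, pyridine, CH2Cl2, −10 → 25 °C
Reagents that add atoms: cyanuric fluoride, Fc1nc(F)nc(F)n1
Why: The carboxylate attacks the triazine and fluoride returns to the acyl carbon; the acyl fluoride is chosen so that no chloride or iodide enters the next step.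

**Step 8**
Reactants: 7 methyl (3E,7E)-10-iodo-4,8-dimethyldeca-3,7-dienoate; 11 (1S,2R,5S)-8-phenylmenthyl 3-fluoro-2-methyl-3-oxopropanoate
Product: 14 keto diester of the tetranor-ent-labdane series (12-methyl 19-(8-phenylmenthyl) 3-oxo-13,14,15,16-tetranor-ent-labd-8(17)-ene-12,19-dioate), via dialkylzinc 12 (not isolated), via 3-oxo ester 13 (not isolated)
Conditions: Et2Zn (neat), CuI (0.3 mol %), 50 °C, then volatiles removed in vacuo; 11, Ni(cod)2 (5 mol %), 2-[2-(diphenylphosphino)ethyl]pyridine (6 mol %), THF, 25 °C; then THF replaced by AcOH, Mn(OAc)3·2H2O (2.2 equiv), Cu(OAc)2·H2O (1 equiv), 25 °C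
Reagents that add atoms: none
Why: Iodine–zinc exchange gives a halide-free dialkylzinc whose nickel-catalysed acyl transfer to the acid fluoride (Negishi-type ketone synthesis) forms C2–C3 and delivers the 2-methyl-3-oxo ester; Mn(OAc)3 then oxidises its manganese enolate to the C4 radical, the closest known reaction type being the Mn(OAc)3/Cu(OAc)2 oxidative free-radical polyene cyclization of 2-alkyl-3-oxo esters. Ring A closes by 6-endo-trig attack of the electrophilic C4 radical on C5 of the C5=C10 olefin, ring B by 6-endo-trig attack of the tertiary C10 radical on C9 of the C8=C9 olefin, and Cu(OAc)2 oxidises the tertiary C8 radical with loss of a C17 hydrogen to the 8(17)-exocyclic olefin. C5 and C10 become trans because the E olefin reacts through a chair-like array, C9 carries its side chain equatorial because the second E olefin reacts through a second chair, and C4 places the ester axial (cis to C20) and the methyl equatorial as in cyclizations of 2-methyl-3-oxo esters. The absolute sense follows from the 8-phenylmenthyl group, whose phenyl ring covers one face of the chelated keto ester radical. The step needs 6-endo over 5-exo closure (secured by the methyl groups on C10 and C8), exocyclic over endocyclic olefin formation (the methyl hydrogens are the most accessible in the copper-mediated termination) and the absence of chloride and iodide, which would capture the C8 radical by ligand transfer (secured by the zinc/fluoride design).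

**Step 9**
Reactants: 14 keto diester of the tetranor-ent-labdane series
Product: 15 triol (13,14,15,16-tetranor-ent-labd-8(17)-ene-3,12,19-triol with the andrographolide configuration)
Conditions: LiAlH4, THF, −78 → 66 °C
Reagents that add atoms: none
Why: Hydride reduction takes the C3 ketone first by axial attack from the face opposite the axial C19 ester and the C20 methyl, giving the equatorial 3-OH cis to C19, and on warming reduces both esters to primary alcohols with release of the auxiliary.

**Step 10**
Reactants: 15 triol
Product: 16 acetonide alcohol (3,19-O-isopropylidene derivative of 15 with free 12-OH)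
Conditions: 2,2-dimethoxypropane, pyridinium p-toluenesulfonate (cat.), CH2Cl2, 25 °C; aqueous work-up
Reagents that add atoms: 2,2-dimethoxypropane, COC(C)(C)OC
Why: Acid-catalysed transacetalization is thermodynamically controlled and only the syn 1,3-diol (3-OH and 19-OH) can close a six-membered dioxane, so the primary C12 alcohol stays free after work-up.

**Step 11**
Reactants: 16 acetonide alcohol
Product: 17 aldehyde (3,19-O-isopropylidene-13,14,15,16-tetranor-ent-labd-8(17)-en-12-al)
Conditions: Dess–Martin periodinane, CH2Cl2, 0 → 25 °C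
Reagents that add atoms: none
Why: Dess–Martin oxidation converts the primary alcohol to the aldehyde under nearly neutral conditions that spare the acetonide, the exocyclic olefin and the C9 stereocenter.

**Step 12**
Reactants: 18 (S)-3-hydroxy-γ-butyrolactone
Product: 19 TBS ether of 18
Conditions: TBSCl, imidazole, DMF, 25 °C
Reagents that add atoms: tert-butyldimethylsilyl chloride, CC(C)(C)[Si](C)(C)Cl
Why: Standard silylation of the secondary alcohol protects the future C14 oxygen and makes it a poor leaving group.

**Step 13**
Reactants: 19 TBS ether of 18; 17 aldehyde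
Product: 20 aldol adduct (12-hydroxy lactone, mixture at C12)
Conditions: LiN(i-Pr)2, THF, −78 °C; then 17, −78 °C
Reagents that add atoms: none
Why: The lithium lactone enolate adds to the aldehyde trans to the neighbouring silyloxy group (C13); the C12 carbinol configuration is irrelevant because both centers become sp2 in the next step.

**Step 14**
Reactants: 20 aldol adduct
Product: 22 TBS ether of andrographolide 3,19-acetonide (14-O-silyl), via 12-mesylate 21 (not isolated)
Conditions: MsCl, Et3N, CH2Cl2, 0 °C; then DBU, 25 °C
Reagents that add atoms: none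
Why: Mesylation and E1cB elimination through the lactone enolate should give the thermodynamically preferred E alkylidene lactone, mesylate being a far better leaving group than the β-silyloxy group.

**Step 15**
Reactants: 22 TBS ether of andrographolide 3,19-acetonide
Product: 23 andrographolide 3,19-acetonide
Conditions: HF·pyridine, pyridine, THF, 0 → 25 °C
Reagents that add atoms: none
Why: Buffered fluoride cleaves the silyl ether without the basic conditions that would eliminate the C14 oxygen and without opening the acetonide.

**Step 16**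
Reactants: 23 andrographolide 3,19-acetonide
Product: 24 andrographolide 3,19-acetonide 14-acetate
Conditions: Ac2O (neat), 140 °C
Reagents that add atoms: acetic anhydride, CC(=O)OC(C)=O
Why: Base-free acetylation of the allylic secondary alcohol installs the leaving group with retention at C14 and avoids the amine-induced elimination.

**Step 17**
Reactants: 24 andrographolide 3,19-acetonide 14-acetate
Product: 25 dienyl butenolide (14-deoxy-11,12-didehydroandrographolide 3,19-acetonide)
Conditions: DBU, CH2Cl2, 25 °C
Reagents that add atoms: none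
Why: Vinylogous E1cB elimination: DBU removes a C11 hydrogen and the extended enolate expels acetate, giving the conjugated 11E diene and the endocyclic butenolide.

**Step 18**
Reactants: 25 dienyl butenolide
Product: 26 silyloxyfuran of 25 (2-TBSO-furan)
Conditions: TBSOTf, Et3N, CH2Cl2, 0 °C
Reagents that add atoms: tert-butyldimethylsilyl trifluoromethanesulfonate, CC(C)(C)[Si](C)(C)OS(=O)(=O)C(F)(F)F
Why: Soft enolization and O-silylation of the butenolide give the aromatic 2-silyloxyfuran, nucleophilic at C15.

**Step 19**
Reactants: 26 silyloxyfuran of 25; 24 andrographolide 3,19-acetonide 14-acetate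
Product: 27 bis-acetonide of the target
Conditions: TBSOTf (0.2 equiv), CH2Cl2, −78 → −40 °C
Reagents that add atoms: none
Why: Proposed new method: catalytic silyl triflate should silylate the lactone carbonyl of 24, the C15 terminus of 26 (its most nucleophilic carbon) adds to C12′ of the activated alkylidene lactone, and the silyl ketene acetal so formed expels the C14′ acetate as silyl acetate while the olefin moves into the ring (vinylogous Mukaiyama–Michael addition then elimination, overall SN2′), the closest known reaction types being Lewis-acid SN2′ substitutions of 2-(acyloxyalkyl)acrylates by silyl enol ethers and the additions of sulfur and nitrogen nucleophiles to C12 of 14-acyloxy andrographolides; C12′ is set by attack anti to the pseudo-axial C14′–O bond (the 14′S acetate leads to the configuration of the target), and C15 by an open antiperiplanar transition state in which the vinyl-decalin arm of the furan points away from the second half.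

**Step 20**
Reactants: 27 bis-acetonide of the target
Product: 28 target
Conditions: AcOH/H2O (7:3), 25 °C
Reagents that add atoms: none
Why: Mild acid hydrolysis removes both isopropylidene acetals; no stereocenter is touched and the exocyclic olefins, the diene and both butenolides tolerate aqueous acetic acid.

**Compound list**
1 | geranyl chloride, (2E)-1-chloro-3,7-dimethylocta-2,6-diene | CC(C)=CCC/C(C)=C/CCl | starting material
2 | methyl (3E)-4,8-dimethylnona-3,7-dienoate | CC(C)=CCC/C(C)=C/CC(=O)OC | intermediate
3 | methyl (3E,7E)-4,8-dimethyl-9-oxonona-3,7-dienoate | O=C/C(C)=C/CC/C(C)=C/CC(=O)OC | intermediate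
4 | methyl (3E,7E)-4,8-dimethyldeca-3,7,9-trienoate | C=C/C(C)=C/CC/C(C)=C/CC(=O)OC | intermediate
5 | B-alkyl-9-borabicyclo[3.3.1]nonane from 4 (boron on C2) | C1CC2CCCC(C1)B2CC/C(C)=C/CC/C(C)=C/CC(=O)OC | intermediate
6 | methyl (3E,7E)-10-hydroxy-4,8-dimethyldeca-3,7-dienoate | OCC/C(C)=C/CC/C(C)=C/CC(=O)OC | intermediate
7 | methyl (3E,7E)-10-iodo-4,8-dimethyldeca-3,7-dienoate | ICC/C(C)=C/CC/C(C)=C/CC(=O)OC | intermediate
8 | (1S,2R,5S)-8-phenylmenthol | C[C@H]1CC[C@@H]([C@H](C1)O)C(C)(C)c1ccccc1 | starting material
9 | methyl Meldrum's acid, 2,2,5-trimethyl-1,3-dioxane-4,6-dione | CC1C(=O)OC(C)(C)OC1=O | starting material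
10 | (1S,2R,5S)-8-phenylmenthyl hydrogen 2-methylmalonate (malonate carbon unassigned) | C[C@H]1CC[C@@H]([C@H](C1)OC(=O)C(C)C(=O)O)C(C)(C)c1ccccc1 | intermediate
11 | (1S,2R,5S)-8-phenylmenthyl 3-fluoro-2-methyl-3-oxopropanoate | C[C@H]1CC[C@@H]([C@H](C1)OC(=O)C(C)C(F)=O)C(C)(C)c1ccccc1 | intermediate
12 | bis[(3E,7E)-10-methoxy-3,7-dimethyl-10-oxodeca-3,7-dienyl]zinc | [Zn](CC/C(C)=C/CC/C(C)=C/CC(=O)OC)CC/C(C)=C/CC/C(C)=C/CC(=O)OC | intermediate
13 | 1-[(1S,2R,5S)-8-phenylmenthyl] 13-methyl (6E,10E)-2,6,10-trimethyl-3-oxotrideca-6,10-dienedioate | C[C@H]1CC[C@@H]([C@H](C1)OC(=O)C(C)C(=O)CC/C(C)=C/CC/C(C)=C/CC(=O)OC)C(C)(C)c1ccccc1 | intermediate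
14 | 12-methyl 19-[(1S,2R,5S)-8-phenylmenthyl] 3-oxo-13,14,15,16-tetranor-ent-labd-8(17)-ene-12,19-dioate; C4, C5, C9, C10 as in andrographolide, ester on C4 axial | C[C@H]1CC[C@@H]([C@H](C1)OC(=O)[C@]5(C)C(=O)CC[C@@]6(C)[C@H](CC(=O)OC)C(=C)CC[C@H]56)C(C)(C)c1ccccc1 | intermediate
15 | 13,14,15,16-tetranor-ent-labd-8(17)-ene-3,12,19-triol, 3-OH equatorial and cis to C19 | OCC[C@@H]2C(=C)CC[C@@H]3[C@](C)(CO)[C@H](O)CC[C@]32C | intermediate
16 | 3,19-O-isopropylidene derivative of 15, free 12-OH | OCC[C@@H]2C(=C)CC[C@@H]3[C@]4(C)COC(C)(C)O[C@@H]4CC[C@]32C | intermediate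
17 | 3,19-O-isopropylidene-13,14,15,16-tetranor-ent-labd-8(17)-en-12-al | O=CC[C@@H]2C(=C)CC[C@@H]3[C@]4(C)COC(C)(C)O[C@@H]4CC[C@]32C | intermediate
18 | (S)-3-hydroxy-γ-butyrolactone, (4S)-4-hydroxyoxolan-2-one | O=C1C[C@H](O)CO1 | starting material
19 | (4S)-4-(tert-butyldimethylsilyloxy)oxolan-2-one | O=C1C[C@H](O[Si](C)(C)C(C)(C)C)CO1 | intermediate
20 | aldol adduct: 12-hydroxy-14-O-TBS-12,13-dihydro derivative of andrographolide 3,19-acetonide (14S; C13 trans to the silyloxy group, C12 mixture) | O=C1OC[C@@H](O[Si](C)(C)C(C)(C)C)C1C(O)C[C@@H]2C(=C)CC[C@@H]3[C@]4(C)COC(C)(C)O[C@@H]4CC[C@]32C | intermediate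
21 | 12-methanesulfonate of 20 | O=C1OC[C@@H](O[Si](C)(C)C(C)(C)C)C1C(OS(C)(=O)=O)C[C@@H]2C(=C)CC[C@@H]3[C@]4(C)COC(C)(C)O[C@@H]4CC[C@]32C | intermediate
22 | 14-O-TBS-3,19-O-isopropylidene-andrographolide (12E,14S) | O=C1OC[C@@H](O[Si](C)(C)C(C)(C)C)/C1=C\C[C@@H]2C(=C)CC[C@@H]3[C@]4(C)COC(C)(C)O[C@@H]4CC[C@]32C | intermediate
23 | 3,19-O-isopropylidene-andrographolide (12E,14S) | O=C1OC[C@@H](O)/C1=C\C[C@@H]2C(=C)CC[C@@H]3[C@]4(C)COC(C)(C)O[C@@H]4CC[C@]32C | intermediate
24 | 14-O-acetyl-3,19-O-isopropylidene-andrographolide (12E,14S) | O=C1OC[C@@H](OC(C)=O)/C1=C\C[C@@H]2C(=C)CC[C@@H]3[C@]4(C)COC(C)(C)O[C@@H]4CC[C@]32C | intermediate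
25 | 3,19-O-isopropylidene-14-deoxy-11,12-didehydroandrographolide (11E) | C=C1CC[C@@H]2[C@]3(C)COC(C)(C)O[C@@H]3CC[C@@]2(C)[C@@H]1/C=C/C1=CCOC1=O | intermediate
26 | 2-(tert-butyldimethylsilyloxy)furan derived from 25, 3-[(E)-2-decalinylvinyl]furan | C=C1CC[C@@H]2[C@]3(C)COC(C)(C)O[C@@H]3CC[C@@]2(C)[C@@H]1/C=C/c1ccoc1O[Si](C)(C)C(C)(C)C | intermediate
27 | 3,19:3′,19′-bis-O-isopropylidene derivative of the target (15R,12′S) | C=C1CC[C@@H]2[C@]3(C)COC(C)(C)O[C@@H]3CC[C@@]2(C)[C@@H]1/C=C/C1=C[C@H]([C@@H](C[C@@H]2C(=C)CC[C@@H]3[C@]4(C)COC(C)(C)O[C@@H]4CC[C@]32C)C2=CCOC2=O)OC1=O | intermediate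
28 | CNP0220272.2, C15–C12′ linked bis-ent-labdane (15R,12′S) | C=C1CC[C@@H]2[C@](C)(CO)[C@H](O)CC[C@@]2(C)[C@@H]1/C=C/C1=C[C@H]([C@@H](C[C@@H]2C(=C)CC[C@@H]3[C@](C)(CO)[C@H](O)CC[C@]32C)C2=CCOC2=O)OC1=O | target

**Step count and risks**
Total step count: 20. Longest linear sequence: 17 steps (steps 1–5, 8–11, 13–20).

Most likely to fail, first: step 19. The facial selectivity at the planar furan carbon C15 may be poor, and acetate may be lost from 24 by elimination before the carbon–carbon bond forms. The fallback uses known chemistry and sets out from 23 and 25. Methyl chloroformate and pyridine would convert 23 into 14-O-methoxycarbonyl-3,19-O-isopropylidene-andrographolide F1. With Pd2(dba)3 (zerovalent palladium) and the enantiomer of trans-N,N′-bis(2-diphenylphosphinobenzoyl)cyclohexane-1,2-diamine that gives the (15R,12′S) dimer, F1 should ionize to the 2-carbonyl π-allyl complex. The methoxide released deprotonates 25, and the furanolate attacks the allyl terminus C12′ under ligand control (Tsuji–Trost allylic alkylation). This comes back to the route at 27.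

Second: step 8. The acid fluoride may enolize instead of transferring its acyl group, or the radical stage may suffer from low face selectivity or termination to the endocyclic olefin. The fallback sets out from 3 and 8 and separates the two events. Luche reduction (NaBH4, CeCl3) of 3 would give methyl (3E,7E)-9-hydroxy-4,8-dimethylnona-3,7-dienoate F2, and CBr4/PPh3 the allylic bromide methyl (3E,7E)-9-bromo-4,8-dimethylnona-3,7-dienoate F3. Heating 8 with 2,2,6-trimethyl-4H-1,3-dioxin-4-one would give (1S,2R,5S)-8-phenylmenthyl 3-oxobutanoate F4, which MeI/K2CO3 methylates to (1S,2R,5S)-8-phenylmenthyl 2-methyl-3-oxobutanoate F5. The dianion of F5 (NaH, then n-BuLi) is alkylated at its terminal carbon by F3 to give 13, which is isolated, purified and cyclized on its own with Mn(OAc)3/Cu(OAc)2 in AcOH, so that a lanthanide triflate additive or another solvent can be screened. This comes back to the route at 14.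

Third: step 14. The base-mediated dehydration may give the Z olefin or eliminate the silyloxy group. The fallback sets out from 16 and 19 and replaces aldol/dehydration by alkylation and selenoxide elimination. Iodination of 16 (I2, PPh3, imidazole) would give the 12-iodide F6. The lithium enolate of 19 is alkylated by F6 trans to the silyloxy group to give the 13-alkyl lactone F7. LiN(i-Pr)2/PhSeBr gives the 13-phenylselanyl lactone F8. Oxidation with H2O2 and syn elimination of the selenoxide, which avoids the oxygen-bearing C14, should give the exocyclic E olefin. This comes back to the route at 22.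

**Further compounds**
F1 | step 19 | 14-O-methoxycarbonyl-3,19-O-isopropylidene-andrographolide | O=C1OC[C@@H](OC(=O)OC)/C1=C\C[C@@H]2C(=C)CC[C@@H]3[C@]4(C)COC(C)(C)O[C@@H]4CC[C@]32C
F2 | step 8 | methyl (3E,7E)-9-hydroxy-4,8-dimethylnona-3,7-dienoate | OC/C(C)=C/CC/C(C)=C/CC(=O)OC
F3 | step 8 | methyl (3E,7E)-9-bromo-4,8-dimethylnona-3,7-dienoate | BrC/C(C)=C/CC/C(C)=C/CC(=O)OC
F4 | step 8 | (1S,2R,5S)-8-phenylmenthyl 3-oxobutanoate | C[C@H]1CC[C@@H]([C@H](C1)OC(=O)CC(C)=O)C(C)(C)c1ccccc1
F5 | step 8 | (1S,2R,5S)-8-phenylmenthyl 2-methyl-3-oxobutanoate | C[C@H]1CC[C@@H]([C@H](C1)OC(=O)C(C)C(C)=O)C(C)(C)c1ccccc1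
F6 | step 14 | 12-iodo-3,19-O-isopropylidene-13,14,15,16-tetranor-ent-labd-8(17)-ene | ICC[C@@H]2C(=C)CC[C@@H]3[C@]4(C)COC(C)(C)O[C@@H]4CC[C@]32C
F7 | step 14 | 14-O-TBS-12,13-dihydro-14-epi-free alkylated lactone (13-alkyl-4-silyloxyoxolan-2-one, C13 trans to the silyloxy group) | O=C1OC[C@@H](O[Si](C)(C)C(C)(C)C)C1CC[C@@H]2C(=C)CC[C@@H]3[C@]4(C)COC(C)(C)O[C@@H]4CC[C@]32C
F8 | step 14 | 13-phenylselanyl derivative of F7 | O=C1OC[C@@H](O[Si](C)(C)C(C)(C)C)C1([Se]c1ccccc1)CC[C@@H]2C(=C)CC[C@@H]3[C@]4(C)COC(C)(C)O[C@@H]4CC[C@]32C
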